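**Retrosynthetic overview**

1. Rings are lettered A to G from the terminal ring with hydroxyls on C2, C4 and C6; in every ring C1 is the ether carbon on the ring A side. The route rests on the C4 oxygen of rings C, E and G, the hydroxyl para to the C1 ether carbon and between the C3 and C5 hydroxyls. These three C4–O bonds are made last and together, by Baeyer–Villiger oxidation of the C4 formyl groups of trialdehyde 25, followed by global hydrogenolysis.
2. 25 is cut at the A–O–B, C–O–D and E–O–F ethers: Ullmann couplings of phenol 4 and of the unmasked C2 phenols of rings C and E with the bromides 19, 19 and 20.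
3. 19 and 20 are cut at the B–O–C type ether: SNAr of the 2,6-bis(benzyloxy)-4-bromophenoxide from 10 on fluoroaldehydes 18 and 13, each C4 formyl group activating the para C1–F bond.
4. Phenols 4 and 10 come from the benzylated aldehydes 2 and 8 by the same oxidation; the C2 oxygen of rings C and E comes from bromination, borylation and oxidation of 13.
5. No ring is closed and there is no stereocentre; the aryl units are joined in the order monomers, dimers (B–C = D–E, F–G), trimer A–C, pentamer A–E, heptamer A–G.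

Key step: step 19

Remark: the target has no stereocentre and its diaryl ether bonds are taken as freely rotating, so no stereocontrol is needed; 1,3,5-tris(benzyloxy)benzene, the tribenzyl ether of phloroglucinol, is taken as a purchasable compound.

**Route**

Step 1
Reactants: 1 1,3,5-tris(benzyloxy)benzene
Product: 2 2,4,6-tris(benzyloxy)benzaldehyde
Conditions: POCl3 (1.2 equiv), DMF, 0 °C → 60 °C; then ice–water, rt
Reagents that add atoms: N,N-dimethylformamide, CN(C)C=O; water, O
Why: Vilsmeier–Haack formylation, in which the chloroiminium ion attacks one of three equivalent ring positions activated by three benzyloxy donors and the formyl group then deactivates the ring against a second attack.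

Step 2
Reactants: 2 2,4,6-tris(benzyloxy)benzaldehyde
Product: 4 2,4,6-tris(benzyloxy)phenol, via formate ester 3 (not isolated)
Conditions: mCPBA, NaHCO3, CH2Cl2, 0 °C → rt; aq. Na2S2O3; then K2CO3 (cat.), MeOH, 0 °C
Reagents that add atoms: meta-chloroperbenzoic acid, OOC(=O)c1cccc(Cl)c1
Why: Baeyer–Villiger (Dakin-type) oxidation in which the aryl group, activated by two ortho and one para benzyloxy donors, migrates in preference to hydride, followed by methanolysis of the aryl formate.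

Step 3
Reactants: 5 4-bromo-2,6-difluorobenzaldehyde; 6 benzyl alcohol
Product: 7 2-(benzyloxy)-4-bromo-6-fluorobenzaldehyde
Conditions: BnOH (1.0 equiv), KOtBu (1.0 equiv), THF, −40 °C → 0 °C
Reagents that add atoms: none
Why: SNAr at one of the two equivalent fluorines ortho to the formyl group, which should stop after one substitution because the benzyloxy group that has entered deactivates the ring and only one equivalent of alkoxide is present in the cold.

Step 4
Reactants: 7 2-(benzyloxy)-4-bromo-6-fluorobenzaldehyde; 6 benzyl alcohol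
Product: 8 2,6-bis(benzyloxy)-4-bromobenzaldehyde
Conditions: BnOH (1.1 equiv), KOtBu (1.1 equiv), THF, 0 °C → 40 °C
Reagents that add atoms: none
Why: Second SNAr at the remaining ortho fluorine, slower than the first and therefore run warmer with a measured charge of alkoxide, and regiochemically unambiguous because fluoride is a far better nucleofuge than the para bromide.

Step 5
Reactants: 8 2,6-bis(benzyloxy)-4-bromobenzaldehyde
Product: 10 2,6-bis(benzyloxy)-4-bromophenol, via bromoaryl formate 9 (not isolated)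
Conditions: mCPBA, NaHCO3, CH2Cl2, 0 °C → rt; aq. Na2S2O3; then K2CO3 (cat.), MeOH, 0 °C
Reagents that add atoms: meta-chloroperbenzoic acid, OOC(=O)c1cccc(Cl)c1
Why: The same Baeyer–Villiger oxidation and formate methanolysis, with aryl migration driven by the two ortho benzyloxy groups, should turn the formyl carbon into the hindered phenol oxygen while the aryl bromide is untouched.

Step 6
Reactants: 11 2,4,6-trifluorobenzaldehyde; 6 benzyl alcohol
Product: 12 2-(benzyloxy)-4,6-difluorobenzaldehyde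
Conditions: BnOH (1.0 equiv), KOtBu (1.0 equiv), toluene, −40 °C → 0 °C
Reagents that add atoms: none
Why: SNAr at one of the two fluorines ortho to the formyl group, which a tight potassium alkoxide ion pair in a weakly polar medium should favour over the para fluorine through coordination to the carbonyl oxygen.

Step 7
Reactants: 12 2-(benzyloxy)-4,6-difluorobenzaldehyde; 6 benzyl alcohol
Product: 13 2,6-bis(benzyloxy)-4-fluorobenzaldehyde
Conditions: BnOH (1.05 equiv), KOtBu (1.05 equiv), toluene–THF, −20 °C → rt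
Reagents that add atoms: none
Why: Second SNAr under the same ion-pair control at the remaining ortho fluorine, leaving the para fluorine for steps 12 and 13.

Step 8
Reactants: 13 2,6-bis(benzyloxy)-4-fluorobenzaldehyde
Product: 14 2,6-bis(benzyloxy)-3-bromo-4-fluorobenzaldehyde
Conditions: NBS (1.05 equiv), MeCN, rt, dark
Reagents that add atoms: N-bromosuccinimide, O=C1CCC(=O)N1Br
Why: Electrophilic aromatic bromination at one of the two equivalent free ring positions, each ortho to one benzyloxy group, para to the other and meta to the formyl group.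

Step 9
Reactants: 14 2,6-bis(benzyloxy)-3-bromo-4-fluorobenzaldehyde
Product: 15 2,6-bis(benzyloxy)-4-fluoro-3-(4,4,5,5-tetramethyl-1,3,2-dioxaborolan-2-yl)benzaldehyde
Conditions: B2pin2, PdCl2(dppf) (5 mol%), KOAc, 1,4-dioxane, 90 °C
Reagents that add atoms: bis(pinacolato)diboron, CC1(C)OB(OC1(C)C)B1OC(C)(C)C(C)(C)O1
Why: Miyaura borylation of the aryl bromide, which tolerates the aldehyde and the aryl fluoride under the weakly basic acetate conditions.

Step 10
Reactants: 15 2,6-bis(benzyloxy)-4-fluoro-3-(4,4,5,5-tetramethyl-1,3,2-dioxaborolan-2-yl)benzaldehyde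
Product: 16 2,6-bis(benzyloxy)-4-fluoro-3-hydroxybenzaldehyde
Conditions: NaBO3·4H2O, THF–H2O, rt
Reagents that add atoms: sodium perborate, [Na+].[O-]OB=O
Why: Oxidation of the aryl boronate by boron-to-oxygen aryl shift, which under these mild conditions should be much faster than any attack of the peroxide on the aldehyde or the activated fluoride.

Step 11
Reactants: 16 2,6-bis(benzyloxy)-4-fluoro-3-hydroxybenzaldehyde; 17 allyl bromide
Product: 18 3-(allyloxy)-2,6-bis(benzyloxy)-4-fluorobenzaldehyde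
Conditions: allyl bromide, K2CO3, acetone, rt
Reagents that add atoms: none
Why: Williamson O-allylation, needed because a free phenoxide ortho to the fluorine would shut down the later SNAr, and fast enough at room temperature to outrun any fluoride displacement.

Step 12
Reactants: 10 2,6-bis(benzyloxy)-4-bromophenol; 18 3-(allyloxy)-2,6-bis(benzyloxy)-4-fluorobenzaldehyde
Product: 19 3-(allyloxy)-2,6-bis(benzyloxy)-4-[2,6-bis(benzyloxy)-4-bromophenoxy]benzaldehyde
Conditions: K2CO3, DMF, 90 °C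
Reagents that add atoms: none
Why: SNAr in which the hindered 2,6-dibenzyloxyphenoxide displaces the fluoride activated by the para formyl group, while the unactivated aryl bromide and the allyl ether do not react.

Step 13
Reactants: 10 2,6-bis(benzyloxy)-4-bromophenol; 13 2,6-bis(benzyloxy)-4-fluorobenzaldehyde
Product: 20 2,6-bis(benzyloxy)-4-[2,6-bis(benzyloxy)-4-bromophenoxy]benzaldehyde
Conditions: K2CO3, DMF, 80 °C
Reagents that add atoms: none
Why: The same para-formyl-activated SNAr, here at a fluorine flanked by two ring hydrogens.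

Step 14
Reactants: 4 2,4,6-tris(benzyloxy)phenol; 19 bromo dimer for rings B–C
Product: 21 rings A–C trimer aldehyde with an allyl ether on C2 of ring C
Conditions: CuI (20 mol%), picolinic acid (40 mol%), K3PO4, DMSO, 90 °C, argon
Reagents that add atoms: none
Why: Ullmann diaryl ether coupling with a copper–picolinic acid catalyst suited to 2,6-disubstituted phenols, at a bromide carbon flanked only by ring hydrogens and with the formyl and allyl groups inert.

Step 15
Reactants: 21 rings A–C trimer allyl ether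
Product: 22 rings A–C trimer with a free hydroxyl on C2 of ring C
Conditions: Pd(PPh3)4 (5 mol%), K2CO3, MeOH–THF, rt
Reagents that add atoms: none
Why: Tsuji–Trost-type deallylation in which zerovalent palladium ionises the allyl aryl ether and methanol takes up the allyl group, leaving benzyl ethers, diaryl ethers and the aldehyde untouched.

Step 16
Reactants: 22 rings A–C trimer phenol; 19 bromo dimer for rings D–E
Product: 23 rings A–E pentamer dialdehyde with an allyl ether on C2 of ring E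
Conditions: CuI (20 mol%), picolinic acid (40 mol%), K3PO4, DMSO, 90 °C, argon
Reagents that add atoms: none
Why: Ullmann diaryl ether coupling of the ring C C2 phenol with the ring D bromide, the same reaction type as step 14 but at a more crowded phenol.

Step 17
Reactants: 23 rings A–E pentamer allyl ether
Product: 24 rings A–E pentamer with a free hydroxyl on C2 of ring E
Conditions: Pd(PPh3)4 (5 mol%), K2CO3, MeOH–THF, rt
Reagents that add atoms: none
Why: The same palladium-catalysed deallylation as in step 15, orthogonal to every other group present.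

Step 18
Reactants: 24 rings A–E pentamer phenol; 20 bromo dimer for rings F–G
Product: 25 rings A–G heptamer trialdehyde (formyl on C4 of rings C, E and G, fifteen benzyl ethers)
Conditions: CuI (20 mol%), picolinic acid (40 mol%), K3PO4, DMSO, 90 °C, argon
Reagents that add atoms: none
Why: Third Ullmann diaryl ether coupling, joining the ring E C2 phenol to the unhindered ring F bromide.

Step 19
Reactants: 25 rings A–G heptamer trialdehyde
Product: 27 pentadeca-O-benzyl heptamer triol, via heptamer triformate 26 (not isolated)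
Conditions: mCPBA (4 equiv), NaHCO3, CH2Cl2, 0 °C → rt; aq. Na2S2O3; then K2CO3 (cat.), MeOH–THF, 0 °C, argon
Reagents that add atoms: meta-chloroperbenzoic acid, OOC(=O)c1cccc(Cl)c1
Why: Each formyl group adds the peracid to give a Criegee adduct, and the aryl group, made strongly migratory by its two ortho benzyloxy groups and the para aryloxy group, shifts from carbon to oxygen with loss of 3-chlorobenzoate to give the aryl formate, which mild methanolysis converts into the C4 phenol. The closest known reaction type is the Baeyer–Villiger (Dakin-type) oxidation of 2,6-dialkoxybenzaldehydes to phenols, the same reaction as in steps 2 and 5. No ring is closed and no stereocentre is formed; the step makes the three C4–O bonds of rings C, E and G. The selectivity needed is aryl over hydride migration (which would give carboxylic acids) and aldehyde oxidation over attack on the electron-rich rings; the ortho,ortho-dialkoxy pattern secures the first, and the bicarbonate buffer, low temperature and a near-stoichiometric charge of peracid should secure the second. All three aldehydes sit in the same 2,6-bis(benzyloxy)-4-aryloxy environment and should react at similar rates, and the phenols stay masked as formates until the oxidant has been quenched.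

Step 20
Reactants: 27 pentadeca-O-benzyl heptamer triol
Product: 28 CNP0292517.0 (target)
Conditions: H2 (1 atm), Pd/C, THF–MeOH, rt, then filtration under argon
Reagents that add atoms: none
Why: Hydrogenolysis of the fifteen aryl benzyl ethers, to which the diaryl ether bonds are inert.

**Compound list**

1 | 1,3,5-tris(benzyloxy)benzene | c1c(OCc2ccccc2)cc(OCc2ccccc2)cc1OCc1ccccc1 | starting material
2 | 2,4,6-tris(benzyloxy)benzaldehyde | O=Cc1c(OCc2ccccc2)cc(OCc2ccccc2)cc1OCc1ccccc1 | intermediate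
3 | 2,4,6-tris(benzyloxy)phenyl formate | O=COc1c(OCc2ccccc2)cc(OCc2ccccc2)cc1OCc1ccccc1 | intermediate (not isolated)
4 | 2,4,6-tris(benzyloxy)phenol | Oc1c(OCc2ccccc2)cc(OCc2ccccc2)cc1OCc1ccccc1 | intermediate
5 | 4-bromo-2,6-difluorobenzaldehyde | O=Cc1c(F)cc(Br)cc1F | starting material
6 | benzyl alcohol | OCc1ccccc1 | starting material
7 | 2-(benzyloxy)-4-bromo-6-fluorobenzaldehyde | O=Cc1c(F)cc(Br)cc1OCc1ccccc1 | intermediate
8 | 2,6-bis(benzyloxy)-4-bromobenzaldehyde | O=Cc1c(OCc2ccccc2)cc(Br)cc1OCc1ccccc1 | intermediate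
9 | 2,6-bis(benzyloxy)-4-bromophenyl formate | O=COc1c(OCc2ccccc2)cc(Br)cc1OCc1ccccc1 | intermediate (not isolated)
10 | 2,6-bis(benzyloxy)-4-bromophenol | Oc1c(OCc2ccccc2)cc(Br)cc1OCc1ccccc1 | intermediate
11 | 2,4,6-trifluorobenzaldehyde | O=Cc1c(F)cc(F)cc1F | starting material
12 | 2-(benzyloxy)-4,6-difluorobenzaldehyde | O=Cc1c(F)cc(F)cc1OCc1ccccc1 | intermediate
13 | 2,6-bis(benzyloxy)-4-fluorobenzaldehyde | O=Cc1c(OCc2ccccc2)cc(F)cc1OCc1ccccc1 | intermediate
14 | 2,6-bis(benzyloxy)-3-bromo-4-fluorobenzaldehyde | O=Cc1c(OCc2ccccc2)cc(F)c(Br)c1OCc1ccccc1 | intermediate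
15 | 2,6-bis(benzyloxy)-4-fluoro-3-(4,4,5,5-tetramethyl-1,3,2-dioxaborolan-2-yl)benzaldehyde | O=Cc1c(OCc2ccccc2)cc(F)c(B2OC(C)(C)C(C)(C)O2)c1OCc1ccccc1 | intermediate
16 | 2,6-bis(benzyloxy)-4-fluoro-3-hydroxybenzaldehyde | O=Cc1c(OCc2ccccc2)cc(F)c(O)c1OCc1ccccc1 | intermediate
17 | allyl bromide | C=CCBr | starting material
18 | 3-(allyloxy)-2,6-bis(benzyloxy)-4-fluorobenzaldehyde | O=Cc1c(OCc2ccccc2)cc(F)c(OCC=C)c1OCc1ccccc1 | intermediate
19 | 3-(allyloxy)-2,6-bis(benzyloxy)-4-[2,6-bis(benzyloxy)-4-bromophenoxy]benzaldehyde (bromo dimer for rings B–C and D–E) | Brc1cc(OCc9ccccc9)c(Oc2cc(OCc9ccccc9)c(C=O)c(OCc9ccccc9)c2OCC=C)c(OCc9ccccc9)c1 | intermediate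
20 | 2,6-bis(benzyloxy)-4-[2,6-bis(benzyloxy)-4-bromophenoxy]benzaldehyde (bromo dimer for rings F–G) | Brc1cc(OCc9ccccc9)c(Oc2cc(OCc9ccccc9)c(C=O)c(OCc9ccccc9)c2)c(OCc9ccccc9)c1 | intermediate
21 | 3-(allyloxy)-2,6-bis(benzyloxy)-4-{2,6-bis(benzyloxy)-4-[2,4,6-tris(benzyloxy)phenoxy]phenoxy}benzaldehyde (rings A–C) | C(c9ccccc9)Oc1cc(OCc9ccccc9)c(Oc2cc(OCc9ccccc9)c(Oc3cc(OCc9ccccc9)c(C=O)c(OCc9ccccc9)c3OCC=C)c(OCc9ccccc9)c2)c(OCc9ccccc9)c1 | intermediate
22 | 2,6-bis(benzyloxy)-3-hydroxy-4-{2,6-bis(benzyloxy)-4-[2,4,6-tris(benzyloxy)phenoxy]phenoxy}benzaldehyde (rings A–C) | C(c9ccccc9)Oc1cc(OCc9ccccc9)c(Oc2cc(OCc9ccccc9)c(Oc3cc(OCc9ccccc9)c(C=O)c(OCc9ccccc9)c3O)c(OCc9ccccc9)c2)c(OCc9ccccc9)c1 | intermediate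
23 | rings A–E pentamer: 22 arylated on the ring C C2 oxygen by C1 of ring D; formyl on C4 of rings C and E, allyl ether on C2 of ring E, eleven benzyl ethers | C(c9ccccc9)Oc1cc(OCc9ccccc9)c(Oc2cc(OCc9ccccc9)c(Oc3cc(OCc9ccccc9)c(C=O)c(OCc9ccccc9)c3Oc3cc(OCc9ccccc9)c(Oc4cc(OCc9ccccc9)c(C=O)c(OCc9ccccc9)c4OCC=C)c(OCc9ccccc9)c3)c(OCc9ccccc9)c2)c(OCc9ccccc9)c1 | intermediate
24 | rings A–E pentamer as 23 but with a free hydroxyl on C2 of ring E | C(c9ccccc9)Oc1cc(OCc9ccccc9)c(Oc2cc(OCc9ccccc9)c(Oc3cc(OCc9ccccc9)c(C=O)c(OCc9ccccc9)c3Oc3cc(OCc9ccccc9)c(Oc4cc(OCc9ccccc9)c(C=O)c(OCc9ccccc9)c4O)c(OCc9ccccc9)c3)c(OCc9ccccc9)c2)c(OCc9ccccc9)c1 | intermediate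
25 | rings A–G heptamer trialdehyde: formyl on C4 of rings C, E and G, fifteen benzyl ethers | C(c9ccccc9)Oc1cc(OCc9ccccc9)c(Oc2cc(OCc9ccccc9)c(Oc3cc(OCc9ccccc9)c(C=O)c(OCc9ccccc9)c3Oc3cc(OCc9ccccc9)c(Oc4cc(OCc9ccccc9)c(C=O)c(OCc9ccccc9)c4Oc4cc(OCc9ccccc9)c(Oc5cc(OCc9ccccc9)c(C=O)c(OCc9ccccc9)c5)c(OCc9ccccc9)c4)c(OCc9ccccc9)c3)c(OCc9ccccc9)c2)c(OCc9ccccc9)c1 | intermediate
26 | heptamer tris(formate): formyloxy on C4 of rings C, E and G, fifteen benzyl ethers | C(c9ccccc9)Oc1cc(OCc9ccccc9)c(Oc2cc(OCc9ccccc9)c(Oc3cc(OCc9ccccc9)c(OC=O)c(OCc9ccccc9)c3Oc3cc(OCc9ccccc9)c(Oc4cc(OCc9ccccc9)c(OC=O)c(OCc9ccccc9)c4Oc4cc(OCc9ccccc9)c(Oc5cc(OCc9ccccc9)c(OC=O)c(OCc9ccccc9)c5)c(OCc9ccccc9)c4)c(OCc9ccccc9)c3)c(OCc9ccccc9)c2)c(OCc9ccccc9)c1 | intermediate (not isolated)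
27 | heptamer triol: free hydroxyl on C4 of rings C, E and G, fifteen benzyl ethers | C(c9ccccc9)Oc1cc(OCc9ccccc9)c(Oc2cc(OCc9ccccc9)c(Oc3cc(OCc9ccccc9)c(O)c(OCc9ccccc9)c3Oc3cc(OCc9ccccc9)c(Oc4cc(OCc9ccccc9)c(O)c(OCc9ccccc9)c4Oc4cc(OCc9ccccc9)c(Oc5cc(OCc9ccccc9)c(O)c(OCc9ccccc9)c5)c(OCc9ccccc9)c4)c(OCc9ccccc9)c3)c(OCc9ccccc9)c2)c(OCc9ccccc9)c1 | intermediate
28 | CNP0292517.0, the fully deprotected rings A–G heptamer | Oc1cc(O)c(Oc2cc(O)c(Oc3cc(O)c(O)c(O)c3Oc3cc(O)c(Oc4cc(O)c(O)c(O)c4Oc4cc(O)c(Oc5cc(O)c(O)c(O)c5)c(O)c4)c(O)c3)c(O)c2)c(O)c1 | target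

**Step count and risks**

Total: 20 steps. Longest linear sequence: 14 steps (steps 6, 7, 8, 9, 10, 11, 12, 14, 15, 16, 17, 18, 19, 20, from 11).

Step 19 (key step). The peracid may attack the benzyloxy-rich rings of the heptamer, one of the three sites may stall or lose hydride instead of aryl (giving an acid), or the liberated phenols may be oxidised during methanolysis. The fallback moves the oxidation forward to the dimers, where only two aryl rings face the peracid, and assembles the heptamer without formyl groups. It sets out from 19 and 20 and comes back to the route at 28. Buffered mCPBA would convert 19 into 3-(allyloxy)-2,6-bis(benzyloxy)-4-[2,6-bis(benzyloxy)-4-bromophenoxy]phenyl formate F1. Methanolysis (K2CO3, MeOH) would give 3-(allyloxy)-2,6-bis(benzyloxy)-4-[2,6-bis(benzyloxy)-4-bromophenoxy]phenol F2, and benzylation with benzyl bromide (K2CO3, DMF) would give 2-(allyloxy)-3,4,5-tris(benzyloxy)-1-[2,6-bis(benzyloxy)-4-bromophenoxy]benzene F3. In the same way 20 would give 2,6-bis(benzyloxy)-4-[2,6-bis(benzyloxy)-4-bromophenoxy]phenyl formate F4, then 2,6-bis(benzyloxy)-4-[2,6-bis(benzyloxy)-4-bromophenoxy]phenol F5, then 1,2,3-tris(benzyloxy)-5-[2,6-bis(benzyloxy)-4-bromophenoxy]benzene F6. Ullmann coupling of 4 with F3 (CuI, picolinic acid, K3PO4, DMSO) would give the formyl-free rings A–C trimer allyl ether F7, and deallylation (Pd(PPh3)4, K2CO3, MeOH) its ring C C2 phenol F8. A second coupling with F3 would give the formyl-free rings A–E pentamer allyl ether F9, and deallylation its ring E C2 phenol F10. Coupling with F6 would give the octadeca-O-benzyl heptamer F11, which hydrogenolysis over Pd/C would convert into 28.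

Step 16 (the same concern applies to step 18, and an analogous detour would serve there). Carbon–oxygen bond formation may be sluggish at a phenol flanked by a benzyloxy group and a bulky aryloxy group with an electron-rich bromide, so that protodebromination or oxidation of the phenoxide takes over. The fallback replaces the copper coupling by fluoride displacement followed by Baeyer–Villiger oxidation, so that the ring D C4 oxygen also comes from a formyl group. It sets out from 21 and comes back to the route at 23. Ethylene glycol and TsOH (toluene, water removal) would mask the ring C aldehyde as the 1,3-dioxolane of the trimer allyl ether F12, so that only the ring D aldehyde is oxidised later. Deallylation (Pd(PPh3)4, K2CO3, MeOH) would give the dioxolane trimer C2 phenol F13. SNAr of its phenoxide on 13 (K2CO3, DMF, 90 °C) would give the rings A–D tetramer with a formyl group on C4 of ring D F14. Buffered mCPBA would give the tetramer ring D formate F15, and methanolysis the tetramer ring D C4 phenol F16. SNAr on 18 would give the rings A–E pentamer allyl ether with the ring C dioxolane and the ring E formyl group F17, and mild acid (PPTS, acetone–H2O) would release the ring C aldehyde to give 23.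

Step 6 (the same concern applies to step 7). The alkoxide may attack the para instead of the ortho fluorine (loss of regiocontrol), substitute more than once, or transfer hydride to the aldehyde. The fallback makes 13 from the regiochemically unambiguous bromide. It sets out from 8 and comes back to the route at 13. Ethylene glycol and TsOH would give 2-[2,6-bis(benzyloxy)-4-bromophenyl]-1,3-dioxolane F18. Bromine–lithium exchange (n-BuLi, THF, −78 °C) would give 2-[2,6-bis(benzyloxy)-4-lithiophenyl]-1,3-dioxolane F19. Quenching with N-fluorobenzenesulfonimide would give 2-[2,6-bis(benzyloxy)-4-fluorophenyl]-1,3-dioxolane F20, and aqueous acid (PPTS, acetone–H2O) would return 13.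

Further compounds
F1 | step 19 | 3-(allyloxy)-2,6-bis(benzyloxy)-4-[2,6-bis(benzyloxy)-4-bromophenoxy]phenyl formate | Brc1cc(OCc9ccccc9)c(Oc2cc(OCc9ccccc9)c(OC=O)c(OCc9ccccc9)c2OCC=C)c(OCc9ccccc9)c1
F2 | step 19 | 3-(allyloxy)-2,6-bis(benzyloxy)-4-[2,6-bis(benzyloxy)-4-bromophenoxy]phenol | Brc1cc(OCc9ccccc9)c(Oc2cc(OCc9ccccc9)c(O)c(OCc9ccccc9)c2OCC=C)c(OCc9ccccc9)c1
F3 | step 19 | 2-(allyloxy)-3,4,5-tris(benzyloxy)-1-[2,6-bis(benzyloxy)-4-bromophenoxy]benzene | Brc1cc(OCc9ccccc9)c(Oc2cc(OCc9ccccc9)c(OCc9ccccc9)c(OCc9ccccc9)c2OCC=C)c(OCc9ccccc9)c1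
F4 | step 19 | 2,6-bis(benzyloxy)-4-[2,6-bis(benzyloxy)-4-bromophenoxy]phenyl formate | Brc1cc(OCc9ccccc9)c(Oc2cc(OCc9ccccc9)c(OC=O)c(OCc9ccccc9)c2)c(OCc9ccccc9)c1
F5 | step 19 | 2,6-bis(benzyloxy)-4-[2,6-bis(benzyloxy)-4-bromophenoxy]phenol | Brc1cc(OCc9ccccc9)c(Oc2cc(OCc9ccccc9)c(O)c(OCc9ccccc9)c2)c(OCc9ccccc9)c1
F6 | step 19 | 1,2,3-tris(benzyloxy)-5-[2,6-bis(benzyloxy)-4-bromophenoxy]benzene | Brc1cc(OCc9ccccc9)c(Oc2cc(OCc9ccccc9)c(OCc9ccccc9)c(OCc9ccccc9)c2)c(OCc9ccccc9)c1
F7 | step 19 | formyl-free rings A–C trimer allyl ether (benzyloxy on C3, C4 and C5 of ring C, eight benzyl ethers) | C(c9ccccc9)Oc1cc(OCc9ccccc9)c(Oc2cc(OCc9ccccc9)c(Oc3cc(OCc9ccccc9)c(OCc9ccccc9)c(OCc9ccccc9)c3OCC=C)c(OCc9ccccc9)c2)c(OCc9ccccc9)c1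
F8 | step 19 | formyl-free rings A–C trimer with free hydroxyl on C2 of ring C | C(c9ccccc9)Oc1cc(OCc9ccccc9)c(Oc2cc(OCc9ccccc9)c(Oc3cc(OCc9ccccc9)c(OCc9ccccc9)c(OCc9ccccc9)c3O)c(OCc9ccccc9)c2)c(OCc9ccccc9)c1
F9 | step 19 | formyl-free rings A–E pentamer allyl ether (thirteen benzyl ethers) | C(c9ccccc9)Oc1cc(OCc9ccccc9)c(Oc2cc(OCc9ccccc9)c(Oc3cc(OCc9ccccc9)c(OCc9ccccc9)c(OCc9ccccc9)c3Oc3cc(OCc9ccccc9)c(Oc4cc(OCc9ccccc9)c(OCc9ccccc9)c(OCc9ccccc9)c4OCC=C)c(OCc9ccccc9)c3)c(OCc9ccccc9)c2)c(OCc9ccccc9)c1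
F10 | step 19 | formyl-free rings A–E pentamer with free hydroxyl on C2 of ring E | C(c9ccccc9)Oc1cc(OCc9ccccc9)c(Oc2cc(OCc9ccccc9)c(Oc3cc(OCc9ccccc9)c(OCc9ccccc9)c(OCc9ccccc9)c3Oc3cc(OCc9ccccc9)c(Oc4cc(OCc9ccccc9)c(OCc9ccccc9)c(OCc9ccccc9)c4O)c(OCc9ccccc9)c3)c(OCc9ccccc9)c2)c(OCc9ccccc9)c1
F11 | step 19 | octadeca-O-benzyl rings A–G heptamer | C(c9ccccc9)Oc1cc(OCc9ccccc9)c(Oc2cc(OCc9ccccc9)c(Oc3cc(OCc9ccccc9)c(OCc9ccccc9)c(OCc9ccccc9)c3Oc3cc(OCc9ccccc9)c(Oc4cc(OCc9ccccc9)c(OCc9ccccc9)c(OCc9ccccc9)c4Oc4cc(OCc9ccccc9)c(Oc5cc(OCc9ccccc9)c(OCc9ccccc9)c(OCc9ccccc9)c5)c(OCc9ccccc9)c4)c(OCc9ccccc9)c3)c(OCc9ccccc9)c2)c(OCc9ccccc9)c1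
F12 | step 16 | rings A–C trimer allyl ether with the ring C formyl group as 1,3-dioxolane | C(c9ccccc9)Oc1cc(OCc9ccccc9)c(Oc2cc(OCc9ccccc9)c(Oc3cc(OCc9ccccc9)c(C4OCCO4)c(OCc9ccccc9)c3OCC=C)c(OCc9ccccc9)c2)c(OCc9ccccc9)c1
F13 | step 16 | rings A–C dioxolane trimer with free hydroxyl on C2 of ring C | C(c9ccccc9)Oc1cc(OCc9ccccc9)c(Oc2cc(OCc9ccccc9)c(Oc3cc(OCc9ccccc9)c(C4OCCO4)c(OCc9ccccc9)c3O)c(OCc9ccccc9)c2)c(OCc9ccccc9)c1
F14 | step 16 | rings A–D tetramer: dioxolane on ring C, formyl on C4 of ring D | C(c9ccccc9)Oc1cc(OCc9ccccc9)c(Oc2cc(OCc9ccccc9)c(Oc3cc(OCc9ccccc9)c(C4OCCO4)c(OCc9ccccc9)c3Oc3cc(OCc9ccccc9)c(C=O)c(OCc9ccccc9)c3)c(OCc9ccccc9)c2)c(OCc9ccccc9)c1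
F15 | step 16 | rings A–D tetramer: dioxolane on ring C, formyloxy on C4 of ring D | C(c9ccccc9)Oc1cc(OCc9ccccc9)c(Oc2cc(OCc9ccccc9)c(Oc3cc(OCc9ccccc9)c(C4OCCO4)c(OCc9ccccc9)c3Oc3cc(OCc9ccccc9)c(OC=O)c(OCc9ccccc9)c3)c(OCc9ccccc9)c2)c(OCc9ccccc9)c1
F16 | step 16 | rings A–D tetramer: dioxolane on ring C, free hydroxyl on C4 of ring D | C(c9ccccc9)Oc1cc(OCc9ccccc9)c(Oc2cc(OCc9ccccc9)c(Oc3cc(OCc9ccccc9)c(C4OCCO4)c(OCc9ccccc9)c3Oc3cc(OCc9ccccc9)c(O)c(OCc9ccccc9)c3)c(OCc9ccccc9)c2)c(OCc9ccccc9)c1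
F17 | step 16 | rings A–E pentamer allyl ether: dioxolane on ring C, formyl on C4 of ring E | C(c9ccccc9)Oc1cc(OCc9ccccc9)c(Oc2cc(OCc9ccccc9)c(Oc3cc(OCc9ccccc9)c(C4OCCO4)c(OCc9ccccc9)c3Oc3cc(OCc9ccccc9)c(Oc4cc(OCc9ccccc9)c(C=O)c(OCc9ccccc9)c4OCC=C)c(OCc9ccccc9)c3)c(OCc9ccccc9)c2)c(OCc9ccccc9)c1
F18 | step 6 | 2-[2,6-bis(benzyloxy)-4-bromophenyl]-1,3-dioxolane | Brc1cc(OCc9ccccc9)c(C2OCCO2)c(OCc9ccccc9)c1
F19 | step 6 | 2-[2,6-bis(benzyloxy)-4-lithiophenyl]-1,3-dioxolane | [Li]c1cc(OCc9ccccc9)c(C2OCCO2)c(OCc9ccccc9)c1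
F20 | step 6 | 2-[2,6-bis(benzyloxy)-4-fluorophenyl]-1,3-dioxolane | Fc1cc(OCc9ccccc9)c(C2OCCO2)c(OCc9ccccc9)c1
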